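The bicyclo[3.2.1]octenone is cut at C1–C2 and C4–C5 (C1 allyl bridgehead, C2=C3(OMe), C4 carbinol, C5 OMe bridgehead, C6 aryl, C7 methyl, C8 ketone). The feature exploited is that the C2–C3–C4 bridge, oxygenated on C3, spans both α-carbons (C1, C5) of the C8 ketone of the cyclopentanone ring C1–C8–C5–C6–C7 and is therefore methoxymalonyl dichloride. One operation C-acylates C1 and C5, closes the six-membered ring C1–C2–C3–C4–C5–C8 and sets both bridgeheads. The precursor is the regiodefined C1=C8 trimethylsilyl enol ether of a 2-allyl-3-methyl-4-aryl-5-methoxycyclopentanone, built from a 4-silyloxycyclopentenone by two cuprate additions.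

Key step: step 11

Remark: (S)-4-(tert-butyldimethylsilyloxy)cyclopent-2-en-1-one is assumed to be purchasable as a single enantiomer; Ar = 3-methoxy-4-(triisopropylsilyloxy)phenyl; locants C1–C8 are those of the target skeleton.

Step 1
Reactants: 1 4-bromo-2-methoxyphenol
Product: 2 (4-bromo-2-methoxyphenoxy)triisopropylsilane
Conditions: iPr3SiCl, imidazole, DMF, rt
Reagents that add atoms: chlorotriisopropylsilane, CC(C)[Si](Cl)(C(C)C)C(C)C
Why: Imidazole-promoted silylation gives an aryl triisopropylsilyl ether, which tolerates organometallics, acid chloride/HCl and brief aqueous base better than a tert-butyldimethylsilyl ether and still falls to fluoride at the end.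

Step 2
Reactants: 2 (4-bromo-2-methoxyphenoxy)triisopropylsilane; 3 (S)-4-(tert-butyldimethylsilyloxy)cyclopent-2-en-1-one
Product: 5 (3R,4S)-4-(tert-butyldimethylsilyloxy)-3-Ar-1-(trimethylsilyloxy)cyclopent-1-ene (Ar trans to OTBS), via arylmagnesium bromide 4 (not isolated)
Conditions: Mg, THF, 50 °C; then 3, CuBr·SMe2 (15 mol %), Me3SiCl, DMPU, THF, −78 °C; Et3N, pentane work-up
Reagents that add atoms: chlorotrimethylsilane, C[Si](C)(C)Cl
Why: Copper-catalysed Grignard conjugate addition with in situ silyl trapping delivers the aryl group anti to the silyloxy substituent, which sets the aryl stereocentre, and freezes the enolate on the aryl side before it can equilibrate and expel silanolate.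

Step 3
Reactants: 5 (3R,4S)-4-(tert-butyldimethylsilyloxy)-3-Ar-1-(trimethylsilyloxy)cyclopent-1-ene
Product: 7 (2S,3S,4S)-4-(tert-butyldimethylsilyloxy)-2-hydroxy-3-Ar-cyclopentan-1-one (each substituent trans to its neighbour), via alpha-silyloxy ketone 6 (not isolated)
Conditions: mCPBA, NaHCO3, CH2Cl2, 0 °C; then citric acid, MeOH, rt
Reagents that add atoms: 3-chloroperoxybenzoic acid, OOC(=O)c1cccc(Cl)c1
Why: Rubottom oxidation epoxidises the electron-rich silyl enol ether anti to the neighbouring aryl group and, after silyl migration, places oxygen on the α-carbon next to the aryl-bearing carbon (this centre is planarised again in step 11, so its configuration is immaterial).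

Step 4
Reactants: 7 (2S,3S,4S)-4-(tert-butyldimethylsilyloxy)-2-hydroxy-3-Ar-cyclopentan-1-one
Product: 8 (2S,3S,4S)-4-(tert-butyldimethylsilyloxy)-2-methoxy-3-Ar-cyclopentan-1-one
Conditions: Me3OBF4, 1,8-bis(dimethylamino)naphthalene, 4 Å MS, CH2Cl2, rt
Reagents that add atoms: trimethyloxonium tetrafluoroborate, C[O+](C)C.F[B-](F)(F)F
Why: Meerwein O-methylation with a non-nucleophilic proton scavenger etherifies the α-ketol without forming an enolate, so neither α-ketol shift nor premature β-elimination should intervene.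

Step 5
Reactants: 8 (2S,3S,4S)-4-(tert-butyldimethylsilyloxy)-2-methoxy-3-Ar-cyclopentan-1-one
Product: 9 (4S,5S)-5-methoxy-4-Ar-cyclopent-2-en-1-one
Conditions: DBU, CH2Cl2, 0 °C
Reagents that add atoms: none
Why: E1cB β-elimination of silanolate through the enolate of the only CH2 α-position unveils the enone and leaves the aryl stereocentre, now γ to the carbonyl, untouched if the exposure to base is kept short and cold.

Step 6
Reactants: 9 (4S,5S)-5-methoxy-4-Ar-cyclopent-2-en-1-one
Product: 10 (4S,5S)-2-iodo-5-methoxy-4-Ar-cyclopent-2-en-1-one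
Conditions: I2, pyridine, CH2Cl2, 0 °C to rt
Reagents that add atoms: iodine, II
Why: Pyridine-mediated α-iodination of the enone (conjugate addition of pyridine, iodination of the enolate, elimination) functionalises the α-carbon under weakly basic conditions that should not deprotonate the γ-aryl CH.

Step 7
Reactants: 10 (4S,5S)-2-iodo-5-methoxy-4-Ar-cyclopent-2-en-1-one; 11 allyltributylstannane
Product: 12 (4S,5S)-2-allyl-5-methoxy-4-Ar-cyclopent-2-en-1-one
Conditions: Pd2(dba)3, AsPh3, CuI, NMP, rt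
Reagents that add atoms: none
Why: Stille coupling of the α-iodoenone, accelerated by CuI and the weakly bound arsine ligand, installs the allyl group at room temperature without base and without touching the stereocentres.

Step 8
Reactants: 12 (4S,5S)-2-allyl-5-methoxy-4-Ar-cyclopent-2-en-1-one
Product: 13 (3R,4S,5S)-2-allyl-5-methoxy-3-methyl-4-Ar-1-(trimethylsilyloxy)cyclopent-1-ene (methyl trans to Ar)
Conditions: MeLi, CuI, Et2O, 0 °C; then Me3SiCl, 12, THF, −78 °C; Et3N, pentane, filtration
Reagents that add atoms: lithium dimethylcuprate (made in the flask from MeLi and CuI), [Li+].C[Cu-]C; chlorotrimethylsilane, C[Si](C)(C)Cl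
Why: Silyl-chloride-accelerated Gilman cuprate conjugate addition delivers methyl anti to the adjacent aryl group, which sets C7, and traps the enolate as the regiodefined tetrasubstituted C1=C8 silyl enol ether.

Step 9
Reactants: 14 dimethyl methoxymalonate
Product: 15 methoxymalonic acid
Conditions: NaOH, H2O/MeOH, rt; then HCl (aq), 0 °C, extraction
Reagents that add atoms: sodium hydroxide, [Na+].[OH-]
Why: Saponification of the diester followed by cold acidification gives the diacid well below the temperature at which malonic acids decarboxylate.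

Step 10
Reactants: 15 methoxymalonic acid
Product: 16 methoxymalonyl dichloride
Conditions: (COCl)2, DMF (cat.), CH2Cl2, 0 °C to rt; bulb-to-bulb distillation, used at once
Reagents that add atoms: oxalyl chloride, ClC(=O)C(=O)Cl
Why: Vilsmeier-catalysed acid chloride formation at room temperature is the standard mild access to malonyl dichlorides and avoids thermal decarboxylation.

Step 11
Reactants: 13 (3R,4S,5S)-2-allyl-5-methoxy-3-methyl-4-Ar-1-(trimethylsilyloxy)cyclopent-1-ene; 16 methoxymalonyl dichloride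
Product: 18 1-allyl-2-hydroxy-3,5-dimethoxy-7-exo-methyl-6-endo-Ar-bicyclo[3.2.1]oct-2-ene-4,8-dione (enolized trione), via C1-acylated acid chloride 17 (not isolated)
Conditions: 16 (1.5 equiv), Et2O, −20 °C to rt; product taken into cold aq. NaHCO3, then acidified with citric acid
Reagents that add atoms: none
Why: Proposed new method: the C1=C8 enol silane is C-acylated at C1 by one acid chloride terminus of 16 (or the derived chlorocarbonyl ketene) with loss of Me3SiCl, and the HCl-promoted C8=C5 enol of 17 is then C-acylated by the second terminus, the closest known reaction being the Effenberger annulation of cyclohexanone enol ethers with malonyl dichloride to bicyclo[3.3.1]nonane-2,4,9-triones. The six-membered ring C1–C2–C3–C4–C5–C8 closes in a 6-(enolendo)-exo-trig mode. C1 is set by approach anti to the adjacent C7 methyl, which A1,2 strain with the C1 allyl group holds pseudo-axial, so allyl ends cis to methyl; C5 is set by the tether, which can reach the C5 enol carbon only from the face of the C1 acyl arm, the face that carries the C6 aryl. The step needs intermolecular acylation at C1 and not C5, at carbon and not oxygen, and anti to methyl: the cuprate-derived regiodefined enol silane secures the site, the C7 methyl the face, and the second bond has no freedom. Enolization of the product to the C2–C3–C4 vinylogous acid removes the otherwise cleavable non-enolizable C4/C8 β-diketone from equilibrium and drives the closure.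

Step 12
Reactants: 18 1-allyl-2-hydroxy-3,5-dimethoxy-7-exo-methyl-6-endo-Ar-bicyclo[3.2.1]oct-2-ene-4,8-dione
Product: 19 1-allyl-3,5-dimethoxy-7-exo-methyl-4,8-dioxo-6-endo-Ar-bicyclo[3.2.1]oct-2-en-2-yl trifluoromethanesulfonate
Conditions: Tf2O, Et3N, CH2Cl2, −78 °C
Reagents that add atoms: trifluoromethanesulfonic anhydride, O=S(=O)(OS(=O)(=O)C(F)(F)F)C(F)(F)F
Why: O-sulfonylation of the vinylogous acid at low temperature should take the C2 oxygen, which is less shielded (the C6 endo aryl and the C5 methoxy flank the C4 oxygen) and more electron-rich (C4 has the inductively withdrawing C5–OMe neighbour), the regiochemistry to be verified by HMBC before going on.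

Step 13
Reactants: 19 1-allyl-3,5-dimethoxy-7-exo-methyl-4,8-dioxo-6-endo-Ar-bicyclo[3.2.1]oct-2-en-2-yl trifluoromethanesulfonate
Product: 20 1-allyl-3,5-dimethoxy-7-exo-methyl-6-endo-Ar-bicyclo[3.2.1]oct-2-ene-4,8-dione
Conditions: Pd(OAc)2 (5 mol %), PPh3, HCO2H, Bu3N, DMF, 60 °C
Reagents that add atoms: none
Why: Palladium-catalysed formate reduction of the β-triflyloxy enone (oxidative addition, formate exchange, decarboxylation, reductive elimination) replaces C2–O by C2–H and should leave the allyl group, both ketones and the aryl silyl ether alone.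

Step 14
Reactants: 20 1-allyl-3,5-dimethoxy-7-exo-methyl-6-endo-Ar-bicyclo[3.2.1]oct-2-ene-4,8-dione
Product: 21 (1R,4S,5R,6S,7R)-1-allyl-4-hydroxy-3,5-dimethoxy-7-methyl-6-Ar-bicyclo[3.2.1]oct-2-en-8-one
Conditions: NaBH4, CeCl3·7H2O, MeOH, −78 °C
Reagents that add atoms: none
Why: Luche 1,2-reduction should take the cerium-activated C4 enone carbonyl in preference to the doubly neopentyl C8 ketone, with hydride arriving on the exo face away from the C6 endo aryl to give the endo (4S) alcohol.

Step 15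
Reactants: 21 (1R,4S,5R,6S,7R)-1-allyl-4-hydroxy-3,5-dimethoxy-7-methyl-6-Ar-bicyclo[3.2.1]oct-2-en-8-one
Product: 22 (1R,4S,5R,6S,7R)-1-allyl-4-hydroxy-6-(4-hydroxy-3-methoxyphenyl)-3,5-dimethoxy-7-methylbicyclo[3.2.1]oct-2-en-8-one
Conditions: Bu4NF, AcOH, THF, 0 °C
Reagents that add atoms: none
Why: Fluoride cleavage of the aryl silyl ether, buffered with acetic acid so that the β-hydroxy ketone is not opened by retro-aldol reaction and the enol ether is not hydrolysed, frees the phenol.

Compound list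
1 | 4-bromo-2-methoxyphenol | COc1cc(Br)ccc1O | starting material
2 | (4-bromo-2-methoxyphenoxy)triisopropylsilane | COc1cc(Br)ccc1O[Si](C(C)C)(C(C)C)C(C)C | intermediate
3 | (S)-4-(tert-butyldimethylsilyloxy)cyclopent-2-en-1-one | O=C1C=C[C@@H](O[Si](C)(C)C(C)(C)C)C1 | starting material
4 | [3-methoxy-4-(triisopropylsilyloxy)phenyl]magnesium bromide | COc1cc([Mg]Br)ccc1O[Si](C(C)C)(C(C)C)C(C)C | intermediate
5 | (3R,4S)-4-(tert-butyldimethylsilyloxy)-3-Ar-1-(trimethylsilyloxy)cyclopent-1-ene | C[Si](C)(C)OC1=C[C@H](c2ccc(O[Si](C(C)C)(C(C)C)C(C)C)c(OC)c2)[C@@H](O[Si](C)(C)C(C)(C)C)C1 | intermediate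
6 | 4-(tert-butyldimethylsilyloxy)-3-Ar-2-(trimethylsilyloxy)cyclopentan-1-one (2,3-trans; 3,4-trans) | O=C1C[C@H](O[Si](C)(C)C(C)(C)C)[C@@H](c2ccc(O[Si](C(C)C)(C(C)C)C(C)C)c(OC)c2)[C@@H]1O[Si](C)(C)C | intermediate
7 | (2S,3S,4S)-4-(tert-butyldimethylsilyloxy)-2-hydroxy-3-Ar-cyclopentan-1-one | O=C1C[C@H](O[Si](C)(C)C(C)(C)C)[C@@H](c2ccc(O[Si](C(C)C)(C(C)C)C(C)C)c(OC)c2)[C@@H]1O | intermediate
8 | (2S,3S,4S)-4-(tert-butyldimethylsilyloxy)-2-methoxy-3-Ar-cyclopentan-1-one | O=C1C[C@H](O[Si](C)(C)C(C)(C)C)[C@@H](c2ccc(O[Si](C(C)C)(C(C)C)C(C)C)c(OC)c2)[C@@H]1OC | intermediate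
9 | (4S,5S)-5-methoxy-4-Ar-cyclopent-2-en-1-one | O=C1C=C[C@@H](c2ccc(O[Si](C(C)C)(C(C)C)C(C)C)c(OC)c2)[C@@H]1OC | intermediate
10 | (4S,5S)-2-iodo-5-methoxy-4-Ar-cyclopent-2-en-1-one | O=C1C(I)=C[C@@H](c2ccc(O[Si](C(C)C)(C(C)C)C(C)C)c(OC)c2)[C@@H]1OC | intermediate
11 | allyltributylstannane | C=CC[Sn](CCCC)(CCCC)CCCC | starting material
12 | (4S,5S)-2-allyl-5-methoxy-4-Ar-cyclopent-2-en-1-one | C=CCC1=C[C@@H](c2ccc(O[Si](C(C)C)(C(C)C)C(C)C)c(OC)c2)[C@H](OC)C1=O | intermediate
13 | (3R,4S,5S)-2-allyl-5-methoxy-3-methyl-4-Ar-1-(trimethylsilyloxy)cyclopent-1-ene | C=CCC1=C(O[Si](C)(C)C)[C@@H](OC)[C@H](c2ccc(O[Si](C(C)C)(C(C)C)C(C)C)c(OC)c2)[C@H]1C | intermediate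
14 | dimethyl methoxymalonate | COC(C(=O)OC)C(=O)OC | starting material
15 | methoxymalonic acid | COC(C(=O)O)C(=O)O | intermediate
16 | methoxymalonyl dichloride | COC(C(=O)Cl)C(=O)Cl | intermediate
17 | 3-(1-allyl-3-methoxy-5-methyl-2-oxo-4-Ar-cyclopentyl)-2-methoxy-3-oxopropanoyl chloride (acyl arm trans to methyl) | C=CC[C@@]1(C(=O)C(OC)C(=O)Cl)C(=O)[C@@H](OC)[C@H](c2ccc(O[Si](C(C)C)(C(C)C)C(C)C)c(OC)c2)[C@H]1C | intermediate
18 | 1-allyl-2-hydroxy-3,5-dimethoxy-7-exo-methyl-6-endo-Ar-bicyclo[3.2.1]oct-2-ene-4,8-dione | C=CC[C@@]12C(O)=C(OC)C(=O)[C@@](OC)(C1=O)[C@H](c1ccc(O[Si](C(C)C)(C(C)C)C(C)C)c(OC)c1)[C@H]2C | intermediate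
19 | 1-allyl-3,5-dimethoxy-7-exo-methyl-4,8-dioxo-6-endo-Ar-bicyclo[3.2.1]oct-2-en-2-yl trifluoromethanesulfonate | C=CC[C@@]12C(OS(=O)(=O)C(F)(F)F)=C(OC)C(=O)[C@@](OC)(C1=O)[C@H](c1ccc(O[Si](C(C)C)(C(C)C)C(C)C)c(OC)c1)[C@H]2C | intermediate
20 | 1-allyl-3,5-dimethoxy-7-exo-methyl-6-endo-Ar-bicyclo[3.2.1]oct-2-ene-4,8-dione | C=CC[C@@]12C=C(OC)C(=O)[C@@](OC)(C1=O)[C@H](c1ccc(O[Si](C(C)C)(C(C)C)C(C)C)c(OC)c1)[C@H]2C | intermediate
21 | (1R,4S,5R,6S,7R)-1-allyl-4-hydroxy-3,5-dimethoxy-7-methyl-6-Ar-bicyclo[3.2.1]oct-2-en-8-one | C=CC[C@@]12C=C(OC)[C@H](O)[C@@](OC)(C1=O)[C@H](c1ccc(O[Si](C(C)C)(C(C)C)C(C)C)c(OC)c1)[C@H]2C | intermediate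
22 | (1R,4S,5R,6S,7R)-1-allyl-4-hydroxy-6-(4-hydroxy-3-methoxyphenyl)-3,5-dimethoxy-7-methylbicyclo[3.2.1]oct-2-en-8-one | C=CC[C@@]12C=C(OC)[C@H](O)[C@@](OC)(C1=O)[C@H](c1ccc(O)c(OC)c1)[C@H]2C | target

Total step count: 15. Longest linear sequence: 13 steps (steps 1–8 and 11–15, from 4-bromo-2-methoxyphenol); steps 9–10 are a two-step side branch to 16.

Steps most likely to fail

1. Step 11 (Proposed new method). What may go wrong: O-acylation in place of C-acylation at the hindered tetrasubstituted enol silane, closure of the C8=C5 enol through oxygen (enol lactone) in the more strained [3.2.1] series, or attack on the methyl-bearing face of C1. Fallback, known reactions only, from 13 to 20: a Lewis-acid-mediated Mukaiyama–Michael addition of 13 to 2-methoxyacrolein (BF3·OEt2, CH2Cl2, −78 °C) forms C1–C2 anti to the methyl group and gives the keto aldehyde F1. An intramolecular aldol reaction of the C5 enol with the aldehyde (pyrrolidine, AcOH) forms C4–C5 and gives the bridged ketol F2. Dess–Martin oxidation gives the C4,C8-dione F3, which can enolize only toward C3. LiN(SiMe3)2/Me3SiCl then gives the silyl enol ether F4, and Saegusa–Ito oxidation with Pd(OAc)2 introduces C2=C3 to give 20. This path fixes the C2/C4 oxidation pattern by the order of bond formation and makes steps 12 and 13 unnecessary; it does not remove the facial question at C1.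

2. Step 12. What may go wrong: sulfonylation of the C4 oxygen, or an unselective mixture, because the two enol oxygens differ only in their bridgehead neighbours. Fallback from 18 to 22, in which the C1 allyl group distinguishes the two oxygens by constitution: N-iodosuccinimide (NaHCO3, MeCN, 0 °C) closes the C2 enol oxygen onto the allyl alkene (5-exo iodoetherification; the C4 oxygen cannot reach it) and gives the cyclic vinylogous ester F5. Luche reduction of the free C4 carbonyl from the exo face, with the same chemoselectivity demand as step 14, gives alcohol F6, and Et3SiOTf/2,6-lutidine gives its triethylsilyl ether F7. Zn/AcOH fragmentation of the β-iodo ether restores the allyl group and gives the C2 ketone F8, which can enolize only toward C3. KN(SiMe3)2/PhNTf2 at −78 °C gives the enol triflate F9, formate reduction as in step 13 gives the bis-silyl ether F10, and Bu4NF/AcOH removes both silyl groups to give 22.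

3. Step 5. What may go wrong: erosion of the aryl stereocentre through base-mediated γ-deprotonation of the product enone and migration of the double bond into conjugation with the aryl ring. Fallback from 8 to 9, which never exposes the enone to an amidine base: aqueous HCl in THF removes the secondary tert-butyldimethylsilyl group and gives the β-hydroxy ketone F11, and thermal syn-elimination with the Burgess reagent (THF, 50 °C) gives 9.

Further compounds
F1 | step 11 | 3-(1-allyl-3-methoxy-5-methyl-2-oxo-4-Ar-cyclopentyl)-2-methoxypropanal (side chain trans to methyl) | C=CC[C@@]1(CC(OC)C=O)C(=O)[C@@H](OC)[C@H](c2ccc(O[Si](C(C)C)(C(C)C)C(C)C)c(OC)c2)[C@H]1C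
F2 | step 11 | 1-allyl-4-hydroxy-3,5-dimethoxy-7-exo-methyl-6-endo-Ar-bicyclo[3.2.1]octan-8-one | C=CC[C@@]12CC(OC)C(O)[C@@](OC)(C1=O)[C@H](c1ccc(O[Si](C(C)C)(C(C)C)C(C)C)c(OC)c1)[C@H]2C
F3 | step 11 | 1-allyl-3,5-dimethoxy-7-exo-methyl-6-endo-Ar-bicyclo[3.2.1]octane-4,8-dione | C=CC[C@@]12CC(OC)C(=O)[C@@](OC)(C1=O)[C@H](c1ccc(O[Si](C(C)C)(C(C)C)C(C)C)c(OC)c1)[C@H]2C
F4 | step 11 | 1-allyl-3,5-dimethoxy-7-exo-methyl-6-endo-Ar-4-(trimethylsilyloxy)bicyclo[3.2.1]oct-3-en-8-one | C=CC[C@@]12CC(OC)=C(O[Si](C)(C)C)[C@@](OC)(C1=O)[C@H](c1ccc(O[Si](C(C)C)(C(C)C)C(C)C)c(OC)c1)[C@H]2C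
F5 | step 12 | iodoether of 18: C2 enol oxygen bonded to the internal carbon of the former allyl group (2-iodomethyl-tetrahydrofuran ring fused at C1–C2), C4 and C8 ketones free | ICC1C[C@@]23C(O1)=C(OC)C(=O)[C@@](OC)(C2=O)[C@H](c4ccc(O[Si](C(C)C)(C(C)C)C(C)C)c(OC)c4)[C@H]3C
F6 | step 12 | C4 endo alcohol of F5 | ICC1C[C@@]23C(O1)=C(OC)[C@H](O)[C@@](OC)(C2=O)[C@H](c4ccc(O[Si](C(C)C)(C(C)C)C(C)C)c(OC)c4)[C@H]3C
F7 | step 12 | C4 triethylsilyl ether of F6 | ICC1C[C@@]23C(O1)=C(OC)[C@H](O[Si](CC)(CC)CC)[C@@](OC)(C2=O)[C@H](c4ccc(O[Si](C(C)C)(C(C)C)C(C)C)c(OC)c4)[C@H]3C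
F8 | step 12 | 1-allyl-3,5-dimethoxy-7-exo-methyl-6-endo-Ar-4-endo-(triethylsilyloxy)bicyclo[3.2.1]octane-2,8-dione | C=CC[C@@]12C(=O)C(OC)[C@H](O[Si](CC)(CC)CC)[C@@](OC)(C1=O)[C@H](c1ccc(O[Si](C(C)C)(C(C)C)C(C)C)c(OC)c1)[C@H]2C
F9 | step 12 | 1-allyl-3,5-dimethoxy-7-exo-methyl-8-oxo-6-endo-Ar-4-endo-(triethylsilyloxy)bicyclo[3.2.1]oct-2-en-2-yl trifluoromethanesulfonate | C=CC[C@@]12C(OS(=O)(=O)C(F)(F)F)=C(OC)[C@H](O[Si](CC)(CC)CC)[C@@](OC)(C1=O)[C@H](c1ccc(O[Si](C(C)C)(C(C)C)C(C)C)c(OC)c1)[C@H]2C
F10 | step 12 | C4 triethylsilyl ether of 21 | C=CC[C@@]12C=C(OC)[C@H](O[Si](CC)(CC)CC)[C@@](OC)(C1=O)[C@H](c1ccc(O[Si](C(C)C)(C(C)C)C(C)C)c(OC)c1)[C@H]2C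
F11 | step 5 | (2S,3R,4S)-4-hydroxy-2-methoxy-3-Ar-cyclopentan-1-one | O=C1C[C@H](O)[C@@H](c2ccc(O[Si](C(C)C)(C(C)C)C(C)C)c(OC)c2)[C@@H]1OC
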